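**Retrosynthetic overview**

- Rings: A para-linked benzene, B meta-linked benzene, C hydroxylated benzene, D quinone (C1 OMe, C2 H, C3 C=O, C4 O–ring B, C5 ethano bridge to ring A, C6 C=O). The target is reached by freeing the ring-C phenol from its methoxymethyl (MOM) ether after oxidative demethylation of a ring-D trimethoxyarene (C3 and C6 become the carbonyls, the C1 methoxy stays).
- Key disconnection: the ether between ring B C3 (meta to its ethano bridge, no activating group) and the oxygen on ring D C4, which is flanked by the C3 oxygen function and the C5 bridge. This bond is made by nickel-mediated loss of CO from a 19-membered aryl benzoate, contracting it to the 18-membered ether.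
- The lactone comes from a seco hydroxy acid (ring-B CO2H, ring-D C4–OH) by macrolactonisation, because an ester forms easily at this hindered oxygen where a direct ether does not.
- The seco acid comes from two Wittig olefinations (B–C and A–D bridges), one SNAr (A–O–C ether) and one hydrogenation, using 2,4,5-trimethoxybenzaldehyde, methyl 3-(bromomethyl)benzoate, 3,4-dihydroxybenzaldehyde and 4-fluorobenzaldehyde.
- Ring order: rings A–D are bought; the macrocycle is closed as the 19-membered lactone (step 12), contracted to the 18-membered ether (step 13), and the quinone is unveiled last.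

Key step: step 13

Remark: both Wittig olefinations should give E/Z mixtures, which are carried on unseparated because step 10 saturates both double bonds; the target has no stereocentre.
Remark: methyl 3-(bromomethyl)benzoate is taken as the commercial ring-B building block, which saves the reduction and bromination of a formyl ester.

**Route**

Step 1
Reactants: 1 2,4,5-trimethoxybenzaldehyde
Product: 3 2,4,5-trimethoxyphenol, via 2,4,5-trimethoxyphenyl formate 2 (not isolated)
Conditions: 30% H2O2 (1.3 equiv), H2SO4 (cat.), MeOH, rt, under Ar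
Reagents that add atoms: hydrogen peroxide, OO
Why: Acid-catalysed Dakin-type (Baeyer–Villiger) oxidation, in which the electron-rich aryl group migrates to oxygen in the peroxide adduct and the formate 2 is methanolysed in the same flask.

Step 2
Reactants: 3 2,4,5-trimethoxyphenol
Product: 4 2-hydroxy-3,5,6-trimethoxybenzaldehyde
Conditions: MgCl2, Et3N, (CH2O)n, MeCN, 80 °C, under Ar; dilute HCl work-up
Reagents that add atoms: paraformaldehyde (as formaldehyde), C=O
Why: Magnesium-mediated ortho-formylation (Casnati–Skattebøl), in which the magnesium phenoxide delivers formaldehyde to the only free ortho carbon and a second formaldehyde oxidises the hydroxymethyl stage by hydride transfer.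

Step 3
Reactants: 4 2-hydroxy-3,5,6-trimethoxybenzaldehyde
Product: 5 2-(hydroxymethyl)-3,4,6-trimethoxyphenol
Conditions: NaBH4, MeOH, 0 °C
Reagents that add atoms: none
Why: Borohydride reduction of an aryl aldehyde, with no other reducible group in 4.

Step 4
Reactants: 5 2-(hydroxymethyl)-3,4,6-trimethoxyphenol
Product: 6 (2-hydroxy-3,5,6-trimethoxybenzyl)triphenylphosphonium bromide
Conditions: Ph3P·HBr (1.0 equiv), MeCN, 80 °C
Reagents that add atoms: triphenylphosphine hydrobromide, Br.c1ccc(cc1)P(c1ccccc1)c1ccccc1
Why: Salicyl alcohols react with Ph3P·HBr through the ortho-quinone methide (or benzylic cation), which the phosphine traps to give the (2-hydroxybenzyl)phosphonium salt without protecting the phenol.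

Step 5
Reactants: 7 methyl 3-(bromomethyl)benzoate
Product: 8 [3-(methoxycarbonyl)benzyl]triphenylphosphonium bromide
Conditions: PPh3, toluene, 110 °C
Reagents that add atoms: triphenylphosphine, c1ccc(cc1)P(c1ccccc1)c1ccccc1
Why: SN2 quaternisation of a benzylic bromide by triphenylphosphine, the salt separating from toluene.

Step 6
Reactants: 9 3,4-dihydroxybenzaldehyde
Product: 10 3-hydroxy-4-(methoxymethoxy)benzaldehyde
Conditions: MOMCl (1.05 equiv), K2CO3, acetone, 0 °C to rt
Reagents that add atoms: chloromethyl methyl ether, COCCl
Why: Selective Williamson-type alkylation, since the 4-hydroxyl is conjugated with the para formyl group, is the more acidic one, and its phenoxide reacts first with one equivalent of the chloride.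

Step 7
Reactants: 10 3-hydroxy-4-(methoxymethoxy)benzaldehyde, 8 [3-(methoxycarbonyl)benzyl]triphenylphosphonium bromide
Product: 11 methyl 3-[2-[3-hydroxy-4-(methoxymethoxy)phenyl]ethenyl]benzoate (E/Z mixture)
Conditions: NaOMe (2.4 equiv), MeOH, 0 °C to rt
Reagents that add atoms: none
Why: Wittig olefination with a semi-stabilised benzylic ylide, the extra base covering the free meta phenol, whose phenoxide is not conjugated with the aldehyde; methoxide cannot scramble the methyl ester.

Step 8
Reactants: 11 methyl 3-[2-[3-hydroxy-4-(methoxymethoxy)phenyl]ethenyl]benzoate, 12 4-fluorobenzaldehyde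
Product: 13 methyl 3-[2-[3-(4-formylphenoxy)-4-(methoxymethoxy)phenyl]ethenyl]benzoate (E/Z mixture)
Conditions: K2CO3, DMF, 110 °C
Reagents that add atoms: none
Why: Nucleophilic aromatic substitution (SNAr), the para formyl group activating the fluoride towards the phenoxide of 11 and serving afterwards as the handle for the second olefination.

Step 9
Reactants: 13 methyl 3-[2-[3-(4-formylphenoxy)-4-(methoxymethoxy)phenyl]ethenyl]benzoate, 6 (2-hydroxy-3,5,6-trimethoxybenzyl)triphenylphosphonium bromide
Product: 14 methyl 3-[2-[3-[4-[2-(2-hydroxy-3,5,6-trimethoxyphenyl)ethenyl]phenoxy]-4-(methoxymethoxy)phenyl]ethenyl]benzoate (E/Z mixture at both alkenes)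
Conditions: 6, LiN(SiMe3)2 (2 equiv per 6), THF, −78 to 0 °C; then 13, 0 °C to rt
Reagents that add atoms: none
Why: Wittig olefination with the phenoxide ylide preformed from 6 at low temperature, which attacks only the aldehyde and leaves the methyl ester untouched.

Step 10
Reactants: 14 bis-stilbene methyl ester
Product: 15 methyl 3-[2-[3-[4-[2-(2-hydroxy-3,5,6-trimethoxyphenyl)ethyl]phenoxy]-4-(methoxymethoxy)phenyl]ethyl]benzoate
Conditions: H2 (1 atm), 10% Pd/C, EtOAc, rt
Reagents that add atoms: none
Why: Heterogeneous catalytic hydrogenation of two stilbene double bonds, with aryl ethers, the MOM ether and the ester inert under neutral conditions.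

Step 11
Reactants: 15 bis(bibenzyl) methyl ester
Product: 16 3-[2-[3-[4-[2-(2-hydroxy-3,5,6-trimethoxyphenyl)ethyl]phenoxy]-4-(methoxymethoxy)phenyl]ethyl]benzoic acid (seco acid)
Conditions: LiOH, THF/MeOH/H2O, 40 °C, under Ar; cold 1 M HCl to pH 4
Reagents that add atoms: lithium hydroxide (hydroxide oxygen), [Li+].[OH-]
Why: Saponification of the methyl ester, with cold work-up at pH 4 to keep the MOM ether and exclusion of air to protect the electron-rich phenoxide.

Step 12
Reactants: 16 seco acid
Product: 18 macrolactone (19-membered aryl benzoate between the ring-B carboxyl and the ring-D C4 oxygen; ring D trimethoxyarene; ring C MOM ether), via mixed 2,4,6-trichlorobenzoic anhydride 17 (not isolated)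
Conditions: 2,4,6-Cl3C6H2COCl, Et3N, THF, rt; then slow addition to DMAP, toluene, 90 °C (about 1 mM)
Reagents that add atoms: 2,4,6-trichlorobenzoyl chloride, O=C(Cl)c1c(Cl)cc(Cl)cc1Cl (its atoms stay in intermediate 17 only)
Why: Yamaguchi macrolactonisation, in which DMAP opens the mixed anhydride at the less hindered carbonyl and the acylpyridinium ion acylates the single free hydroxyl (ring-D phenol) under high dilution.

Step 13
Reactants: 18 macrolactone
Product: 19 macrocyclic diaryl ether (18-membered; ring B C3 bonded to the ring-D C4 oxygen; ring D trimethoxyarene; ring C MOM ether)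
Conditions: Ni(cod)2 (0.5 equiv), dcypt [3,4-bis(dicyclohexylphosphino)thiophene] (1.0 equiv), K3PO4 (1.5 equiv), mesitylene, 150 °C, slow Ar stream
Reagents that add atoms: none
Why: Proposed new method: zerovalent nickel bearing the electron-rich chelating diphosphine dcypt is expected to add oxidatively to the C(acyl)–O bond of lactone 18, the resulting divalent acyl nickel aryloxide loses CO by de-insertion to an aryl nickel aryloxide, and C–O reductive elimination joins ring B C3 to the ring-D oxygen. The closest known reaction type is the intermolecular decarbonylative etherification of aryl esters with Ni(cod)2 or Pd(OAc)2 and dcypt, shown mainly for azine carboxylates; a plain benzoate with a 2,6-disubstituted, electron-rich aryloxide lies outside that scope. The 18-membered ring arises by contraction of the 19-membered lactone (one ring atom leaves as CO), so the ring is already closed and aryl and aryloxide never leave the metal, which excludes crossover and oligomers. No stereocentre is formed. The step needs site selectivity for the acyl–oxygen bond over the aryl–oxygen bonds: 18 holds a single ester, its aryl–oxygen side is electron-rich and flanked on both sides, and the methyl, MOM and diaryl ethers on non-fused benzene rings are not cleaved by this catalyst without a reductant. The argon stream removes CO, which would otherwise reverse the de-insertion and bind nickel as carbonyl complexes, and the high nickel loading is accepted for the same reason.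

Step 14
Reactants: 19 macrocyclic diaryl ether
Product: 20 MOM-protected methoxyquinone (ring D 2-methoxy-1,4-benzoquinone carrying the aryloxy group at C4 and the bridge at C5)
Conditions: (NH4)2Ce(NO3)6 (2.5 equiv), MeCN/H2O 3:1, 0 °C, 20 min
Reagents that add atoms: water, O
Why: Oxidative demethylation with tetravalent cerium, in which the most electron-rich ring (D) forms a radical cation, water adds at the methoxy-bearing carbons C3 and C6 (the para pair with the two strongest donors), and loss of two methanol gives the para-quinone that keeps the C1 methoxy group; ring C stays masked as its MOM ether so no free phenol meets the oxidant.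

Step 15
Reactants: 20 MOM-protected methoxyquinone
Product: 21 CNP0332646.0 (target)
Conditions: TFA, wet CH2Cl2, 0 °C to rt
Reagents that add atoms: none
Why: Acid-catalysed cleavage of the aryl methoxymethyl acetal, using a non-nucleophilic acid so that the aryloxy and methoxy groups on the quinone (both vinylogous esters) are not exchanged.

**Compound list**

1 | 2,4,5-trimethoxybenzaldehyde | COc1cc(OC)c(C=O)cc1OC | starting material
2 | 2,4,5-trimethoxyphenyl formate | COc1cc(OC)c(OC=O)cc1OC | intermediate
3 | 2,4,5-trimethoxyphenol | COc1cc(OC)c(O)cc1OC | intermediate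
4 | 2-hydroxy-3,5,6-trimethoxybenzaldehyde | COc1cc(OC)c(O)c(C=O)c1OC | intermediate
5 | 2-(hydroxymethyl)-3,4,6-trimethoxyphenol | COc1cc(OC)c(O)c(CO)c1OC | intermediate
6 | (2-hydroxy-3,5,6-trimethoxybenzyl)triphenylphosphonium bromide | COc1cc(OC)c(O)c(C[P+](c2ccccc2)(c2ccccc2)c2ccccc2)c1OC.[Br-] | intermediate
7 | methyl 3-(bromomethyl)benzoate | COC(=O)c1cccc(CBr)c1 | starting material
8 | [3-(methoxycarbonyl)benzyl]triphenylphosphonium bromide | COC(=O)c1cccc(C[P+](c2ccccc2)(c2ccccc2)c2ccccc2)c1.[Br-] | intermediate
9 | 3,4-dihydroxybenzaldehyde | O=Cc1ccc(O)c(O)c1 | starting material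
10 | 3-hydroxy-4-(methoxymethoxy)benzaldehyde | COCOc1ccc(C=O)cc1O | intermediate
11 | methyl 3-[2-[3-hydroxy-4-(methoxymethoxy)phenyl]ethenyl]benzoate (E/Z mixture) | COC(=O)c1cccc(C=Cc2ccc(OCOC)c(O)c2)c1 | intermediate
12 | 4-fluorobenzaldehyde | O=Cc1ccc(F)cc1 | starting material
13 | methyl 3-[2-[3-(4-formylphenoxy)-4-(methoxymethoxy)phenyl]ethenyl]benzoate (E/Z mixture) | COC(=O)c1cccc(C=Cc2ccc(OCOC)c(Oc3ccc(C=O)cc3)c2)c1 | intermediate
14 | methyl 3-[2-[3-[4-[2-(2-hydroxy-3,5,6-trimethoxyphenyl)ethenyl]phenoxy]-4-(methoxymethoxy)phenyl]ethenyl]benzoate (E/Z mixture at both alkenes) | COC(=O)c1cccc(C=Cc2ccc(OCOC)c(Oc3ccc(C=Cc4c(O)c(OC)cc(OC)c4OC)cc3)c2)c1 | intermediate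
15 | methyl 3-[2-[3-[4-[2-(2-hydroxy-3,5,6-trimethoxyphenyl)ethyl]phenoxy]-4-(methoxymethoxy)phenyl]ethyl]benzoate | COC(=O)c1cccc(CCc2ccc(OCOC)c(Oc3ccc(CCc4c(O)c(OC)cc(OC)c4OC)cc3)c2)c1 | intermediate
16 | 3-[2-[3-[4-[2-(2-hydroxy-3,5,6-trimethoxyphenyl)ethyl]phenoxy]-4-(methoxymethoxy)phenyl]ethyl]benzoic acid (seco acid) | OC(=O)c1cccc(CCc2ccc(OCOC)c(Oc3ccc(CCc4c(O)c(OC)cc(OC)c4OC)cc3)c2)c1 | intermediate
17 | mixed anhydride of 16 with 2,4,6-trichlorobenzoic acid | O=C(OC(=O)c1c(Cl)cc(Cl)cc1Cl)c1cccc(CCc2ccc(OCOC)c(Oc3ccc(CCc4c(O)c(OC)cc(OC)c4OC)cc3)c2)c1 | intermediate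
18 | 19-membered macrolactone (aryl benzoate of ring B on the ring-D C4 oxygen; ring D trimethoxyarene; ring C MOM ether) | COc1cc(OC)c2OC(=O)c3cccc(c3)CCc3ccc(OCOC)c(c3)Oc3ccc(cc3)CCc2c1OC | intermediate
19 | 18-membered macrocyclic diaryl ether (ring D trimethoxyarene; ring C MOM ether) | COc1cc(OC)c2Oc3cccc(c3)CCc3ccc(OCOC)c(c3)Oc3ccc(cc3)CCc2c1OC | intermediate
20 | MOM-protected macrocyclic methoxyquinone | COC1=CC(=O)C2=C(CCc3ccc(cc3)Oc3cc(ccc3OCOC)CCc3cccc(c3)O2)C1=O | intermediate
21 | CNP0332646.0 (macrocyclic bis(bibenzyl) methoxyquinone with free ring-C phenol) | COC1=CC(=O)C2=C(CCc3ccc(cc3)Oc3cc(ccc3O)CCc3cccc(c3)O2)C1=O | target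

**Step count and risks**

Total step count: 15. Longest linear sequence: 11 steps (from 1 through steps 1–4 and 9–15).

Steps most likely to fail:

1. Step 13 (Proposed new method). Process at risk: oxidative addition into the acyl–oxygen bond of an ester with an electron-rich, doubly ortho-substituted aryloxide may be too slow. The acyl nickel aryloxide may also return to the ester or lose nickel as carbonyl complexes before C–O reductive elimination. The fallback is an intramolecular Ullmann etherification, which is known chemistry. It sets out from 10.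
   - Wittig olefination of 10 with (3-bromobenzyl)triphenylphosphonium bromide (NaOMe, MeOH) should give the bromostilbene phenol F1.
   - SNAr with 12 (K2CO3, DMF, 110 °C) should give the diaryl ether aldehyde F2.
   - Wittig olefination with the ylide of 6 (LiN(SiMe3)2, THF) should give the bis-stilbene F3.
   - Diimide (TsNHNH2, NaOAc, THF/H2O, reflux) should saturate both alkenes and keep the C–Br bond, giving the bromo phenol F4.
   - CuI, picolinic acid and K3PO4 in DMSO at 90 °C under high dilution should close the ring B–oxygen bond, and the fallback comes back to the route at 19.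

2. Step 14. Process at risk: hydration of the arene radical cation at the other para pair (C1 methoxy and C4 aryloxy), which would expel the ring-B phenoxide and open the macrocycle. Early loss of the MOM group followed by oxidation of the ring-C phenol is a second concern. The fallback removes the regiochemical question and sets out from 19.
   - BBr3 (CH2Cl2, −78 °C to rt) should cleave the three methyl ethers and the MOM ether, leaving both diaryl ethers and giving the tetraphenol F5.
   - Air or Ag2O should oxidise its trihydroxylated ring D to the hydroxyquinone F6. This is the only para-quinone that ring can form, and the ortho-quinone is its tautomer.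
   - Me3SiCHN2 (toluene/MeOH, 0 °C, one equivalent) should methylate the acidic vinylogous-acid hydroxyl in preference to the ring-C phenol, and the fallback comes back to the route at 21.

3. Step 12. Process at risk: intermolecular acylation to dimers and oligomers, and slow acylation of the hindered phenol so that the mixed anhydride disproportionates. The fallback is a palladium-catalysed carbonylative ring closure, which builds the lactone from an aryl iodide, CO and the phenol and keeps the acylating species at catalyst concentration. It sets out from 10.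
   - The same four operations as in the fallback to step 13, but with (3-iodobenzyl)triphenylphosphonium bromide, should give in turn the iodostilbene phenol F7, the diaryl ether aldehyde F8, the bis-stilbene F9 and the iodo phenol F10.
   - Pd(OAc)2, Xantphos, CO (1 atm) and Et3N in toluene at 90 °C with slow addition of F10 should give the aryl ester, and the fallback comes back to the route at 18.

**Further compounds**

F1 | step 13 | 5-[2-(3-bromophenyl)ethenyl]-2-(methoxymethoxy)phenol (E/Z mixture) | COCOc1ccc(C=Cc2cccc(Br)c2)cc1O
F2 | step 13 | 4-[5-[2-(3-bromophenyl)ethenyl]-2-(methoxymethoxy)phenoxy]benzaldehyde (E/Z mixture) | COCOc1ccc(C=Cc2cccc(Br)c2)cc1Oc1ccc(C=O)cc1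
F3 | step 13 | 2-[2-[4-[5-[2-(3-bromophenyl)ethenyl]-2-(methoxymethoxy)phenoxy]phenyl]ethenyl]-3,4,6-trimethoxyphenol (E/Z mixture at both alkenes) | COCOc1ccc(C=Cc2cccc(Br)c2)cc1Oc1ccc(C=Cc2c(O)c(OC)cc(OC)c2OC)cc1
F4 | step 13 | 2-[2-[4-[5-[2-(3-bromophenyl)ethyl]-2-(methoxymethoxy)phenoxy]phenyl]ethyl]-3,4,6-trimethoxyphenol | COCOc1ccc(CCc2cccc(Br)c2)cc1Oc1ccc(CCc2c(O)c(OC)cc(OC)c2OC)cc1
F5 | step 14 | macrocyclic diaryl ether tetraphenol (ring D 1,3,6-trihydroxy, ring C hydroxy) | Oc1cc(O)c2Oc3cccc(c3)CCc3ccc(O)c(c3)Oc3ccc(cc3)CCc2c1O
F6 | step 14 | macrocyclic hydroxyquinone (O-demethyl analogue of the target) | OC1=CC(=O)C2=C(CCc3ccc(cc3)Oc3cc(ccc3O)CCc3cccc(c3)O2)C1=O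
F7 | step 12 | 5-[2-(3-iodophenyl)ethenyl]-2-(methoxymethoxy)phenol (E/Z mixture) | COCOc1ccc(C=Cc2cccc(I)c2)cc1O
F8 | step 12 | 4-[5-[2-(3-iodophenyl)ethenyl]-2-(methoxymethoxy)phenoxy]benzaldehyde (E/Z mixture) | COCOc1ccc(C=Cc2cccc(I)c2)cc1Oc1ccc(C=O)cc1
F9 | step 12 | 2-[2-[4-[5-[2-(3-iodophenyl)ethenyl]-2-(methoxymethoxy)phenoxy]phenyl]ethenyl]-3,4,6-trimethoxyphenol (E/Z mixture at both alkenes) | COCOc1ccc(C=Cc2cccc(I)c2)cc1Oc1ccc(C=Cc2c(O)c(OC)cc(OC)c2OC)cc1
F10 | step 12 | 2-[2-[4-[5-[2-(3-iodophenyl)ethyl]-2-(methoxymethoxy)phenoxy]phenyl]ethyl]-3,4,6-trimethoxyphenol | COCOc1ccc(CCc2cccc(I)c2)cc1Oc1ccc(CCc2c(O)c(OC)cc(OC)c2OC)cc1
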